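**Plan**

- Retrosynthesis cuts first the two aryl–CH2 bonds at C3 and C5 of the central ring (each bridge carbon goes back to an aminomethyl group on a wing), then the C1–C(=O) and C2–O bonds of the central ring, then the gem-dimethyl C–C bonds of each wing (back to an acylphloroglucinol).
- Enabling feature: C1 (butanoyl) and C2 (OH) are neighbours on the central benzene ring, which is what the C(=O)–O unit of butyric acid delivers across a C1≡C2 aryne; the oxygen on C6, next to aryne carbon C1, fixes the direction of addition.
- Forward: 3,5-dimethoxyphenol → ortho-silylaryl triflate → aryne insertion into butyric acid → demethylation to the butanoylphloroglucinol core. The aryne step is run on the bare ring, before the wings are attached, because their enolised triketones would neither survive n-BuLi nor leave an aryne untouched.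
- Wings: 2,4,6-trihydroxyacetophenone and 2,4,6-trihydroxypropiophenone are each dearomatised by gem-dimethylation and aminomethylated; the two Mannich bases are then joined one after the other to the equivalent positions C3 and C5 of the core.
- No ring is formed anywhere (all three rings come from the starting benzene rings), and the target is achiral, so no stereochemistry has to be set.

Key step: step 3

Remark: the enolised polyketones interconvert freely between enol tautomers; each is written in the tautomer that matches the target SMILES.

**Route**

Step 1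
Reactants: 1 3,5-dimethoxyphenol
Product: 2 2-bromo-3,5-dimethoxyphenol
Conditions: NBS (1.0 equiv), CH2Cl2, −78 °C to rt
Reagents that add atoms: N-bromosuccinimide, O=C1CCC(=O)N1Br
Why: Electrophilic aromatic bromination with one equivalent of NBS at low temperature in a non-polar solvent should go mainly ortho to the free hydroxyl (hydrogen-bond-assisted delivery, and the competing site between the two methoxy groups is the more hindered), with any 4-bromo isomer removed by chromatography.

Step 2
Reactants: 2 2-bromo-3,5-dimethoxyphenol
Product: 6 3,5-dimethoxy-2-(trimethylsilyl)phenyl trifluoromethanesulfonate, via aryl trimethylsilyl ether 3 (not isolated), via aryllithium 4 (not isolated), via lithium 2-silylphenoxide 5 (not isolated)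
Conditions: HMDS, THF, 70 °C, then volatiles removed; n-BuLi, THF, −78 °C; Tf2O, −78 °C to rt
Reagents that add atoms: hexamethyldisilazane, C[Si](C)(C)N[Si](C)(C)C; trifluoromethanesulfonic anhydride, O=S(=O)(OS(=O)(=O)C(F)(F)F)C(F)(F)F
Why: O-silylation, bromine–lithium exchange, anionic 1,3 O→C silyl shift (retro-Brook rearrangement) and O-triflation of the resulting phenoxide form the standard one-flask entry to ortho-silylaryl triflates, the exchange being faster than attack of n-BuLi on the silyl ether and the methoxy groups being inert.

Step 3
Reactants: 6 3,5-dimethoxy-2-(trimethylsilyl)phenyl trifluoromethanesulfonate; 7 butyric acid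
Product: 9 1-(2-hydroxy-4,6-dimethoxyphenyl)butan-1-one, via 3,5-dimethoxybenzyne 8 (not isolated)
Conditions: CsF (4 equiv), 6 (1.5 equiv), 7 (1.0 equiv), THF, 125 °C, sealed tube; aq. HCl work-up
Reagents that add atoms: none
Why: Fluoride attack on silicon with loss of triflate unveils the C1≡C2 aryne 8; caesium butyrate adds through oxygen to C2, the aryne carbon remote from the C6 methoxy group, so the aryl anion arises at C1 beside the inductively withdrawing C6–O bond, and this anion attacks the neighbouring ester carbonyl to give a four-membered benzoxetene alkoxide that opens to the C2 phenoxide and the C1 ketone. The closest known reaction type is the insertion of arynes into the acyl C–O bond of carboxylic acids (an aryne σ-insertion ending in an anionic ortho-Fries-type 1,3 O→C acyl shift), which gives ortho-hydroxyaryl ketones. No ring is closed in the product (the four-membered ring is transient) and no stereocentre is formed. The step needs regioselective O-addition at C2 and acyl transfer faster than protonation of the C1 anion: the first is secured by the C6 methoxy group next to the triple bond (aryne distortion towards attack at the distal carbon, with C3–H offering no steric resistance), the second by holding the acid as its caesium salt with excess CsF at 125 °C and using it as the limiting component. Only this regiochemistry gives the 2,4,6-trioxygenated pattern of the central ring.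

Step 4
Reactants: 9 1-(2-hydroxy-4,6-dimethoxyphenyl)butan-1-one
Product: 10 1-(2,4,6-trihydroxyphenyl)butan-1-one
Conditions: BBr3 (6 equiv), CH2Cl2, −78 °C to rt; H2O
Reagents that add atoms: none
Why: Lewis-acid cleavage of aryl methyl ethers with BBr3 (bromide attack on the O-methyl of the boron-complexed ethers) should remove both methyl groups while the chelated ortho-acylphenol is a spectator, and it is placed before any acid-sensitive wing is present.

Step 5
Reactants: 11 2,4,6-trihydroxyacetophenone
Product: 12 acetylfilicinic acid (2-acetyl-3,5-dihydroxy-6,6-dimethylcyclohexa-2,4-dien-1-one)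
Conditions: NaOMe (3 equiv), MeI (2.2 equiv), MeOH, 0 °C to rt; aq. HCl
Reagents that add atoms: iodomethane, CI
Why: Dearomative double C-methylation of the acylphloroglucinol polyanion (enolate C-alkylation) puts both methyl groups on one ring carbon to give the non-aromatic vinylogous acid, whose delocalised anion is less nucleophilic than its precursors, so limiting MeI should hold the reaction at the gem-dimethyl stage; ring-dimethyl and trimethyl by-products are removed by crystallisation or chromatography.

Step 6
Reactants: 12 acetylfilicinic acid
Product: 13 2-acetyl-4-[(dimethylamino)methyl]-3,5-dihydroxy-6,6-dimethylcyclohexa-2,4-dien-1-one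
Conditions: CH2=NMe2+ I− (1.5 equiv), Et3N (1 equiv), CH2Cl2, 0 °C, slow addition of 12
Reagents that add atoms: dimethylmethylideneammonium iodide, C=[N+](C)C.[I-]
Why: Mannich reaction with a preformed iminium salt at the only ring CH of the vinylogous acid (C4, between the two enol carbons), where slow addition to excess iminium keeps free 12 away from the product and so suppresses the symmetrical methylene-bis by-product.

Step 7
Reactants: 10 1-(2,4,6-trihydroxyphenyl)butan-1-one; 13 2-acetyl-4-[(dimethylamino)methyl]-3,5-dihydroxy-6,6-dimethylcyclohexa-2,4-dien-1-one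
Product: 15 2-acetyl-4-[(3-butanoyl-2,4,6-trihydroxyphenyl)methyl]-3,5-dihydroxy-6,6-dimethylcyclohexa-2,4-dien-1-one, via exocyclic enone 14 (not isolated)
Conditions: 10 (3 equiv), MeCN, 60 °C; 1 M HCl wash
Reagents that add atoms: none
Why: Retro-Mannich/Michael sequence (quinone-methide-type alkylation): E1cB loss of dimethylamine from the zwitterionic Mannich base gives the exocyclic enone 14, which is captured at carbon by the electron-rich phloroglucinol ring (Friedel–Crafts-type conjugate addition) and re-enolises; the two free ring positions of 10 are equivalent and its excess disfavours a second alkylation.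

Step 8
Reactants: 16 2,4,6-trihydroxypropiophenone
Product: 17 propanoylfilicinic acid (3,5-dihydroxy-6,6-dimethyl-2-propanoylcyclohexa-2,4-dien-1-one)
Conditions: NaOMe (3 equiv), MeI (2.2 equiv), MeOH, 0 °C to rt; aq. HCl
Reagents that add atoms: iodomethane, CI
Why: The same dearomative gem-C-methylation (enolate C-alkylation) as in step 5, the extra methylene of the acyl chain having no influence on the ring chemistry.

Step 9
Reactants: 17 propanoylfilicinic acid
Product: 18 4-[(dimethylamino)methyl]-3,5-dihydroxy-6,6-dimethyl-2-propanoylcyclohexa-2,4-dien-1-one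
Conditions: CH2=NMe2+ I− (1.5 equiv), Et3N (1 equiv), CH2Cl2, 0 °C, slow addition of 17
Reagents that add atoms: dimethylmethylideneammonium iodide, C=[N+](C)C.[I-]
Why: Mannich reaction at the single ring CH of the vinylogous acid, as in step 6.

Step 10
Reactants: 15 2-acetyl-4-[(3-butanoyl-2,4,6-trihydroxyphenyl)methyl]-3,5-dihydroxy-6,6-dimethylcyclohexa-2,4-dien-1-one; 18 4-[(dimethylamino)methyl]-3,5-dihydroxy-6,6-dimethyl-2-propanoylcyclohexa-2,4-dien-1-one
Product: 20 target CNP0325527.0 (butanoylphloroglucinol core carrying a methylene-linked acetylfilicinic acid unit at C3 and a methylene-linked propanoylfilicinic acid unit at C5), via exocyclic enone 19 (not isolated)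
Conditions: 18 (1.2 equiv), MeCN, 60 °C; 1 M HCl wash
Reagents that add atoms: none
Why: The same retro-Mannich/Michael alkylation as in step 7, now site-specific because C5 of the central ring is the only carbon nucleophile left in 15 (every ring carbon of the acetyl wing is substituted).

**Compound list**

1 | 3,5-dimethoxyphenol | COc1cc(O)cc(OC)c1 | starting material
2 | 2-bromo-3,5-dimethoxyphenol | COc1cc(O)c(Br)c(OC)c1 | intermediate
3 | (2-bromo-3,5-dimethoxyphenoxy)trimethylsilane | COc1cc(O[Si](C)(C)C)c(Br)c(OC)c1 | intermediate
4 | [2,4-dimethoxy-6-(trimethylsilyloxy)phenyl]lithium | [Li]c1c(OC)cc(OC)cc1O[Si](C)(C)C | intermediate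
5 | lithium 3,5-dimethoxy-2-(trimethylsilyl)phenoxide | [Li]Oc1cc(OC)cc(OC)c1[Si](C)(C)C | intermediate
6 | 3,5-dimethoxy-2-(trimethylsilyl)phenyl trifluoromethanesulfonate | COc1cc(OC)c([Si](C)(C)C)c(OS(=O)(=O)C(F)(F)F)c1 | intermediate
7 | butyric acid | CCCC(=O)O | starting material
8 | 3,5-dimethoxybenzyne (1,2-didehydro-3,5-dimethoxybenzene) | COC1=CC(OC)=CC#C1 | intermediate
9 | 1-(2-hydroxy-4,6-dimethoxyphenyl)butan-1-one | CCCC(=O)c1c(O)cc(OC)cc1OC | intermediate
10 | 1-(2,4,6-trihydroxyphenyl)butan-1-one | CCCC(=O)c1c(O)cc(O)cc1O | intermediate
11 | 2,4,6-trihydroxyacetophenone | CC(=O)c1c(O)cc(O)cc1O | starting material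
12 | acetylfilicinic acid (2-acetyl-3,5-dihydroxy-6,6-dimethylcyclohexa-2,4-dien-1-one) | CC(=O)C1=C(O)C=C(O)C(C)(C)C1=O | intermediate
13 | 2-acetyl-4-[(dimethylamino)methyl]-3,5-dihydroxy-6,6-dimethylcyclohexa-2,4-dien-1-one | CC(=O)C1=C(O)C(CN(C)C)=C(O)C(C)(C)C1=O | intermediate
14 | 2-acetyl-3-hydroxy-6,6-dimethyl-4-methylidenecyclohex-2-ene-1,5-dione | CC(=O)C1=C(O)C(=C)C(=O)C(C)(C)C1=O | intermediate
15 | 2-acetyl-4-[(3-butanoyl-2,4,6-trihydroxyphenyl)methyl]-3,5-dihydroxy-6,6-dimethylcyclohexa-2,4-dien-1-one | CCCC(=O)c1c(O)cc(O)c(CC2=C(O)C(C)(C)C(=O)C(C(C)=O)=C2O)c1O | intermediate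
16 | 2,4,6-trihydroxypropiophenone | CCC(=O)c1c(O)cc(O)cc1O | starting material
17 | propanoylfilicinic acid (3,5-dihydroxy-6,6-dimethyl-2-propanoylcyclohexa-2,4-dien-1-one) | CCC(=O)C1=C(O)C=C(O)C(C)(C)C1=O | intermediate
18 | 4-[(dimethylamino)methyl]-3,5-dihydroxy-6,6-dimethyl-2-propanoylcyclohexa-2,4-dien-1-one | CCC(=O)C1=C(O)C(CN(C)C)=C(O)C(C)(C)C1=O | intermediate
19 | 3-hydroxy-6,6-dimethyl-4-methylidene-2-propanoylcyclohex-2-ene-1,5-dione | CCC(=O)C1=C(O)C(=C)C(=O)C(C)(C)C1=O | intermediate
20 | 2-acetyl-4-[[3-butanoyl-5-[(2,6-dihydroxy-3,3-dimethyl-4-oxo-5-propanoylcyclohexa-1,5-dien-1-yl)methyl]-2,4,6-trihydroxyphenyl]methyl]-3,5-dihydroxy-6,6-dimethylcyclohexa-2,4-dien-1-one | CCCC(=O)c1c(O)c(CC2=C(O)C(C)(C)C(=O)C(C(C)=O)=C2O)c(O)c(CC2=C(O)C(C)(C)C(=O)C(C(=O)CC)=C2O)c1O | target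

**Summary**

Total step count: 10. Longest linear sequence: 6 steps (steps 1, 2, 3, 4, 7, 10).

Steps most likely to fail:

Step 3. The C1 aryl anion may be protonated by the acid before the acyl group migrates, so that net O–H insertion replaces C–O insertion and no C1–C(=O) bond forms. The fallback accepts this outcome on purpose. From 6 and 7, the aryne is captured as an O-arylation (CsF, MeCN, rt) to give 3,5-dimethoxyphenyl butanoate F1. A Lewis-acid Fries rearrangement (BF3·OEt2, 90 °C) then moves the butanoyl group to the ring carbon ortho to the phenol oxygen, and the route is rejoined at 9.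

Step 7. The first-formed dimer may be alkylated a second time by the exocyclic enone, and the Mannich base may collapse into the symmetrical wing dimer if amine loss outpaces capture. The fallback gives up the preformed electrophile: from 10 (large excess) and 12, the partners are bridged in one flask with aqueous formaldehyde in dilute aqueous KOH at rt (hydroxymethylation of the wing, dehydration and conjugate addition), then acidified and separated. This makes no new compound (F0) and comes back to the route at 15.

Step 10. At the temperature needed to alkylate the last, hindered aromatic carbon, the liberated amine may promote retro-Michael cleavage and recombination of the bridge already present, scrambling the wings. The fallback reverses the polarity of the bond formation. From 15, the single aromatic CH is aminomethylated (CH2=NMe2+ I−, Et3N, CH2Cl2, 0 °C) to give 2-acetyl-4-[[3-butanoyl-5-[(dimethylamino)methyl]-2,4,6-trihydroxyphenyl]methyl]-3,5-dihydroxy-6,6-dimethylcyclohexa-2,4-dien-1-one F2. On gentle warming with 17, a far stronger carbon nucleophile than the arene, F2 loses dimethylamine to the ortho-quinone methide 4-[(5-acetyl-2,6-dihydroxy-3,3-dimethyl-4-oxocyclohexa-1,5-dien-1-yl)methyl]-2-butanoyl-3,5-dihydroxy-6-methylidenecyclohexa-2,4-dien-1-one F3. The ring CH of 17 adds to F3 to give 20 directly.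

Further compounds
F1 | step 3 | 3,5-dimethoxyphenyl butanoate | CCCC(=O)Oc1cc(OC)cc(OC)c1
F0 | step 7 | none | none
F2 | step 10 | 2-acetyl-4-[[3-butanoyl-5-[(dimethylamino)methyl]-2,4,6-trihydroxyphenyl]methyl]-3,5-dihydroxy-6,6-dimethylcyclohexa-2,4-dien-1-one | CCCC(=O)c1c(O)c(CN(C)C)c(O)c(CC2=C(O)C(C)(C)C(=O)C(C(C)=O)=C2O)c1O
F3 | step 10 | 4-[(5-acetyl-2,6-dihydroxy-3,3-dimethyl-4-oxocyclohexa-1,5-dien-1-yl)methyl]-2-butanoyl-3,5-dihydroxy-6-methylidenecyclohexa-2,4-dien-1-one | CCCC(=O)C1=C(O)C(CC2=C(O)C(C)(C)C(=O)C(C(C)=O)=C2O)=C(O)C(=C)C1=O
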